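**Strategy.** Everything rests on cutting the 3(2H)-furanone (O–C3=C2–C1(=O)–C10, germacrane numbering) into a methyl ketone (C2–C3, carrying the Z-C4=C5 olefin) and a glycidic acyl unit (C1 with the trans C9–C10 epoxide). In one operation the ketone enolate is acylated at C1 and the oxygen of the resulting 1,3-diketonate opens the epoxide at the quaternary carbon C10 (5-exo, inversion). This joins the two halves, builds the furanone, transfers the Sharpless-set epoxide stereochemistry to C10 and frees the C9 hydroxyl for the methacrylate. The precursor is an epoxy acyl imidazolide. The ten-membered ring and lactone are closed later by CrCl2-mediated allylation (C6–C7).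

Key step: step 8

Remark: carbons are numbered C1 (ketone), C2=C3 (furanone enol ether), C4(C15)=C5, C6 (lactone carbinol), C7, C8 (OH), C9 (methacrylate), C10 (C14 methyl, furanone oxygen), C11(=C13)–C12 (lactone); the target is (6R,7R,8S,9S,10S). Both enantiomers of glyceraldehyde acetonide are assumed to be purchasable.

Step 1
Reactants: 1 but-2-yn-1-ol
Product: 2 (Z)-3-iodobut-2-en-1-ol
Conditions: NaAlH2(OCH2CH2OMe)2, THF, 0 to 23 °C; then I2, THF, −78 °C
Reagents that add atoms: iodine, II
Why: Hydroxyl-directed trans-hydroalumination of the propargylic alcohol followed by iodinolysis with retention should give the Z-vinyl iodide, so the anti addition fixes the geometry of the future C4=C5 bond.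

Step 2
Reactants: 2 (Z)-3-iodobut-2-en-1-ol
Product: 3 4-methoxybenzyl ether of 2
Conditions: NaH, 4-methoxybenzyl chloride, Bu4NI (cat.), THF, 0 to 23 °C
Reagents that add atoms: 4-methoxybenzyl chloride, COc1ccc(CCl)cc1
Why: Williamson etherification of the primary allylic alkoxide; the vinyl iodide is inert to NaH.

Step 3
Reactants: 3 4-methoxybenzyl ether of 2
Product: 4 (3Z)-5-[(4-methoxybenzyl)oxy]-3-methylpent-3-en-2-one
Conditions: t-BuLi (2.1 equiv), Et2O, −78 °C; then N-methoxy-N-methylacetamide, −78 to 0 °C; aq. NH4Cl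
Reagents that add atoms: N-methoxy-N-methylacetamide, CC(=O)N(C)OC
Why: Iodine–lithium exchange gives a Z-vinyllithium that is configurationally stable at −78 °C and is acylated once by the Weinreb amide (Weinreb ketone synthesis), so the acetyl group ends cis to C6.

Step 4
Reactants: 5 (S)-2,2-dimethyl-1,3-dioxolane-4-carbaldehyde
Product: 6 ethyl (2E)-3-[(4R)-2,2-dimethyl-1,3-dioxolan-4-yl]-2-methylprop-2-enoate
Conditions: ethyl 2-(triphenylphosphoranylidene)propanoate, CH2Cl2, 23 °C
Reagents that add atoms: ethyl 2-(triphenylphosphoranylidene)propanoate, CCOC(=O)C(C)=P(c1ccccc1)(c1ccccc1)c1ccccc1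
Why: Wittig olefination with the stabilised α-branched ylide should give the E-trisubstituted enoate (ester trans to C8) without epimerising the α-alkoxy aldehyde, whose stereocentre becomes C8.

Step 5
Reactants: 6 ethyl (2E)-3-[(4R)-2,2-dimethyl-1,3-dioxolan-4-yl]-2-methylprop-2-enoate
Product: 7 (2E)-3-[(4R)-2,2-dimethyl-1,3-dioxolan-4-yl]-2-methylprop-2-en-1-ol
Conditions: i-Bu2AlH, CH2Cl2, −78 °C
Reagents that add atoms: none
Why: 1,2-Reduction of the enoate by the aluminium hydride at low temperature gives the E-allylic alcohol needed for directed epoxidation and leaves the acetonide untouched.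

Step 6
Reactants: 7 (2E)-3-[(4R)-2,2-dimethyl-1,3-dioxolan-4-yl]-2-methylprop-2-en-1-ol
Product: 8 [(2S,3S)-3-[(4S)-2,2-dimethyl-1,3-dioxolan-4-yl]-2-methyloxiran-2-yl]methanol
Conditions: Ti(OiPr)4 (cat.), L-(+)-diethyl tartrate (cat.), t-BuOOH, 4 Å molecular sieves, CH2Cl2, −20 °C
Reagents that add atoms: tert-butyl hydroperoxide, CC(C)(C)OO
Why: Sharpless asymmetric epoxidation delivers oxygen to one face of the E-allylic alcohol under reagent control (L-(+)-tartrate gives the 2S,3S epoxide of E-allylic alcohols), setting C9 and C10 of the trans epoxide.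

Step 7
Reactants: 8 [(2S,3S)-3-[(4S)-2,2-dimethyl-1,3-dioxolan-4-yl]-2-methyloxiran-2-yl]methanol
Product: 9 (2R,3S)-3-[(4S)-2,2-dimethyl-1,3-dioxolan-4-yl]-2-methyloxirane-2-carboxylic acid
Conditions: TEMPO (cat.), NaOCl (cat.), NaClO2, MeCN/phosphate buffer pH 6.7, 35 °C
Reagents that add atoms: sodium chlorite NaClO2, [Na+].[O-]Cl=O
Why: The TEMPO/NaOCl/NaClO2 oxidation takes the primary alcohol to the acid at near-neutral pH, which the epoxide and the acetonide should tolerate.

Step 8
Reactants: 9 (2R,3S)-3-[(4S)-2,2-dimethyl-1,3-dioxolan-4-yl]-2-methyloxirane-2-carboxylic acid; 4 (3Z)-5-[(4-methoxybenzyl)oxy]-3-methylpent-3-en-2-one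
Product: 12 (2S)-2-{(S)-[(4S)-2,2-dimethyl-1,3-dioxolan-4-yl](hydroxy)methyl}-5-[(2Z)-4-(4-methoxybenzyloxy)but-2-en-2-yl]-2-methylfuran-3(2H)-one, via acyl imidazolide 10 (not isolated), via epoxy diketone lithium enolate 11 (not isolated)
Conditions: 9, 1,1'-carbonyldiimidazole, THF, 23 °C; separately 4, LiN(SiMe3)2 (3.2 equiv), THF, −78 °C; add the imidazolide solution, −78 to 0 °C; DMPU, 0 to 40 °C; AcOH, −20 °C
Reagents that add atoms: none
Why: Proposed new method: the acid is activated as acyl imidazolide 10, the kinetic α'-enolate of 4 attacks C1 (crossed Claisen acylation, the product being drained as diketonate 11 by the excess base), and on warming the enolate oxygen on C3 displaces the epoxide oxygen at C10, forming the O–C10 bond and the C9 alkoxide. The closest known reactions are the C-acylation of ketone lithium enolates by acyl imidazolides and the base-mediated cyclisation of 4-halo-1,3-diketones to 3(2H)-furanones; here the epoxide replaces the halide as leaving group. The furanone ring closes in the 5-exo-tet mode, which should be preferred over 6-endo attack at C9 by ring size, by the SN2-activating carbonyl at C1, and because C9 is deactivated and shielded by the neighbouring C8 acetal oxygen. C10 is set by SN2 inversion of the Sharpless epoxide (ionisation is disfavoured next to the carbonyl), and C9 keeps its configuration because its C–O bond is not touched. The step needs C- rather than O-acylation and α' rather than γ deprotonation of the enone, which the lithium counter-ion, the bulky amide base and −78 °C should secure; the lithium alkoxide is quenched cold with AcOH to limit retro-aldol cleavage of C9–C10.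

Step 9
Reactants: 12 furanone alcohol
Product: 13 methacrylate (2-methylprop-2-enoate) of the C9 hydroxyl of 12, stereocentres as in 12
Conditions: methacrylic anhydride, DMAP (cat.), Et3N, CH2Cl2, 0 to 23 °C
Reagents that add atoms: methacrylic anhydride, C=C(C)C(=O)OC(=O)C(C)=C
Why: DMAP-catalysed acyl transfer (Steglich-type) to the only free hydroxyl; the mild amine base should not trigger retro-aldol cleavage of the β-hydroxy ketone.

Step 10
Reactants: 13 methacrylate acetonide
Product: 14 (1S,2S)-2,3-dihydroxy-1-[(2S)-furanon-2-yl]propyl methacrylate (C7,C8-diol, furanone side chain as in 12)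
Conditions: AcOH/H2O 4:1, 40 °C
Reagents that add atoms: none
Why: Acid-catalysed hydrolysis of the terminal isopropylidene acetal; the PMB ether, the methacrylate and the vinylogous ester should be stable to aqueous AcOH.

Step 11
Reactants: 14 diol
Product: 15 bis(triethylsilyl) ether of 14 (C7–O and C8–O)
Conditions: Et3SiOTf, 2,6-lutidine, CH2Cl2, −78 °C
Reagents that add atoms: triethylsilyl triflate, CC[Si](CC)(CC)OS(=O)(=O)C(F)(F)F
Why: Silylation of both hydroxyls at low temperature blocks C8 before any acyl migration from C9 and prepares the primary position for selective oxidation.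

Step 12
Reactants: 15 bis(triethylsilyl) ether
Product: 16 C7 aldehyde with the C8 triethylsilyl ether and C9 methacrylate retained
Conditions: (COCl)2, DMSO, CH2Cl2, −78 to −40 °C; then Et3N, −78 °C
Reagents that add atoms: none
Why: Swern conditions cleave and oxidise primary triethylsilyl ethers selectively through the alkoxysulfonium salt while the secondary one survives; the base is added cold to avoid β-elimination of the C9 ester.

Step 13
Reactants: 16 aldehyde
Product: 17 Baylis–Hillman-type alcohol, methyl 2-methylidene-3-hydroxy ester at C11–C12 (C7 carbinol as a mixture of epimers)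
Conditions: methyl 2-bromoacrylate, CrCl2, NiCl2 (cat.), DMF, 23 °C
Reagents that add atoms: methyl 2-bromoacrylate, C=C(Br)C(=O)OC
Why: Nozaki–Hiyama–Kishi coupling of the α-bromoacrylate adds chemoselectively to the aldehyde under neutral conditions, without the amine base of a Morita–Baylis–Hillman reaction that would eliminate the C9 ester; the new C7 carbinol is erased in the next step.

Step 14
Reactants: 17 Baylis–Hillman-type alcohol
Product: 18 methyl (Z)-2-(bromomethyl)alk-2-enoate (C7=C11, CH2Br cis to C8)
Conditions: N-bromosuccinimide, Me2S (premixed), CH2Cl2, 0 to 23 °C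
Reagents that add atoms: N-bromosuccinimide, O=C1CCC(=O)N1Br
Why: Corey–Kim-type bromination of the Baylis–Hillman alcohol proceeds with allylic transposition (SN2') to the thermodynamically preferred Z-2-(bromomethyl)enoate.

Step 15
Reactants: 18 allylic bromide PMB ether
Product: 19 C6 allylic alcohol
Conditions: DDQ, CH2Cl2/pH 7 buffer, 0 °C
Reagents that add atoms: none
Why: Oxidative cleavage of the PMB ether by DDQ through the benzylic oxocarbenium ion, orthogonal to the silyl ether, the allylic bromide and the esters.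

Step 16
Reactants: 19 C6 allylic alcohol
Product: 20 Z-enal (C6 aldehyde)
Conditions: Dess–Martin periodinane, NaHCO3, CH2Cl2, 0 °C
Reagents that add atoms: none
Why: Dess–Martin oxidation of the allylic alcohol under buffered conditions should give the Z-enal without isomerisation.

Step 17
Reactants: 20 Z-enal allylic bromide
Product: 22 C8 triethylsilyl ether of the target, via macrocyclic hydroxy ester 21 (not isolated)
Conditions: CrCl2 (excess), THF, 23 °C, slow addition to about 2 mM; then camphorsulfonic acid (cat.), CH2Cl2, 23 °C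
Reagents that add atoms: none
Why: Intramolecular Nozaki–Hiyama–Kishi (Barbier-type) allylation: the allylchromium adds through its γ-carbon C7 to the aldehyde C6 in a cyclic transition state, closing the ten-membered carbocycle, and macrocyclic stereocontrol (equilibrating allylchromium, ring-constrained transition state) is relied on to place C6–O anti to C7–C8 and trans to the C8 silyloxy group; acid then closes the γ-lactone onto the only free hydroxyl.

Step 18
Reactants: 22 C8 triethylsilyl ether of the target
Product: 23 target, (6R,7R,8S,9S,10S)-8-hydroxy-9-methacryloyloxy furanoheliangolide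
Conditions: HF·pyridine, pyridine, THF, 0 °C
Reagents that add atoms: none
Why: Buffered fluoride cleavage of the secondary triethylsilyl ether should leave the methacrylate, the α-methylene lactone and the furanone intact.

**Compound list**

1 | but-2-yn-1-ol | CC#CCO | starting material
2 | (Z)-3-iodobut-2-en-1-ol | C/C(I)=C/CO | intermediate
3 | 1-({[(2Z)-3-iodobut-2-en-1-yl]oxy}methyl)-4-methoxybenzene | C/C(I)=C/COCc1ccc(OC)cc1 | intermediate
4 | (3Z)-5-[(4-methoxybenzyl)oxy]-3-methylpent-3-en-2-one | CC(=O)/C(C)=C\COCc1ccc(OC)cc1 | intermediate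
5 | (S)-2,2-dimethyl-1,3-dioxolane-4-carbaldehyde | O=C[C@@H]1COC(C)(C)O1 | starting material
6 | ethyl (2E)-3-[(4R)-2,2-dimethyl-1,3-dioxolan-4-yl]-2-methylprop-2-enoate | CCOC(=O)/C(C)=C/[C@@H]1COC(C)(C)O1 | intermediate
7 | (2E)-3-[(4R)-2,2-dimethyl-1,3-dioxolan-4-yl]-2-methylprop-2-en-1-ol | OC/C(C)=C/[C@@H]1COC(C)(C)O1 | intermediate
8 | [(2S,3S)-3-[(4S)-2,2-dimethyl-1,3-dioxolan-4-yl]-2-methyloxiran-2-yl]methanol | OC[C@]1(C)O[C@H]1[C@@H]2COC(C)(C)O2 | intermediate
9 | (2R,3S)-3-[(4S)-2,2-dimethyl-1,3-dioxolan-4-yl]-2-methyloxirane-2-carboxylic acid | OC(=O)[C@]1(C)O[C@H]1[C@@H]2COC(C)(C)O2 | intermediate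
10 | acyl imidazolide of 9 | O=C(n1ccnc1)[C@]1(C)O[C@H]1[C@@H]2COC(C)(C)O2 | intermediate
11 | (4Z)-1-[(2R,3S)-3-[(4S)-2,2-dimethyl-1,3-dioxolan-4-yl]-2-methyloxiran-2-yl]-6-[(4-methoxybenzyl)oxy]-4-methylhex-4-ene-1,3-dione (present as its lithium enolate) | O=C(CC(=O)/C(C)=C\COCc1ccc(OC)cc1)[C@]1(C)O[C@H]1[C@@H]2COC(C)(C)O2 | intermediate
12 | (2S)-2-{(S)-[(4S)-2,2-dimethyl-1,3-dioxolan-4-yl](hydroxy)methyl}-5-[(2Z)-4-(4-methoxybenzyloxy)but-2-en-2-yl]-2-methylfuran-3(2H)-one | O[C@@H]([C@@H]1COC(C)(C)O1)[C@]2(C)OC(/C(C)=C\COCc3ccc(OC)cc3)=CC2=O | intermediate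
13 | C9 methacrylate of 12 | C=C(C)C(=O)O[C@@H]([C@@H]1COC(C)(C)O1)[C@]2(C)OC(/C(C)=C\COCc3ccc(OC)cc3)=CC2=O | intermediate
14 | (1S,2S)-2,3-dihydroxy-1-{(2S)-5-[(2Z)-4-(4-methoxybenzyloxy)but-2-en-2-yl]-2-methyl-3-oxo-2,3-dihydrofuran-2-yl}propyl 2-methylprop-2-enoate | C=C(C)C(=O)O[C@@H]([C@@H](O)CO)[C@]1(C)OC(/C(C)=C\COCc2ccc(OC)cc2)=CC1=O | intermediate
15 | bis(triethylsilyl) ether of 14 | C=C(C)C(=O)O[C@@H]([C@@H](O[Si](CC)(CC)CC)CO[Si](CC)(CC)CC)[C@]1(C)OC(/C(C)=C\COCc2ccc(OC)cc2)=CC1=O | intermediate
16 | C7 aldehyde (C8 triethylsilyl ether, C9 methacrylate) | C=C(C)C(=O)O[C@@H]([C@@H](O[Si](CC)(CC)CC)C=O)[C@]1(C)OC(/C(C)=C\COCc2ccc(OC)cc2)=CC1=O | intermediate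
17 | Baylis–Hillman-type alcohol, methyl 3-hydroxy-2-methylidene ester (C7 epimers) | C=C(C)C(=O)O[C@@H]([C@@H](O[Si](CC)(CC)CC)C(O)C(=C)C(=O)OC)[C@]1(C)OC(/C(C)=C\COCc2ccc(OC)cc2)=CC1=O | intermediate
18 | methyl (Z)-2-(bromomethyl)enoate, PMB ether | C=C(C)C(=O)O[C@@H]([C@@H](O[Si](CC)(CC)CC)/C=C(\CBr)C(=O)OC)[C@]1(C)OC(/C(C)=C\COCc2ccc(OC)cc2)=CC1=O | intermediate
19 | methyl (Z)-2-(bromomethyl)enoate, C6 allylic alcohol | C=C(C)C(=O)O[C@@H]([C@@H](O[Si](CC)(CC)CC)/C=C(\CBr)C(=O)OC)[C@]1(C)OC(/C(C)=C\CO)=CC1=O | intermediate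
20 | methyl (Z)-2-(bromomethyl)enoate, C6 Z-enal | C=C(C)C(=O)O[C@@H]([C@@H](O[Si](CC)(CC)CC)/C=C(\CBr)C(=O)OC)[C@]1(C)OC(/C(C)=C\C=O)=CC1=O | intermediate
21 | macrocyclic C6 hydroxy methyl ester (ten-membered ring closed, lactone open) | C=C(C)C(=O)O[C@H]1[C@@H](O[Si](CC)(CC)CC)[C@@H](C(=C)C(=O)OC)[C@H](O)/C=C(/C)C2=CC(=O)[C@@]1(C)O2 | intermediate
22 | C8 triethylsilyl ether of the target | C=C(C)C(=O)O[C@H]1[C@@H](O[Si](CC)(CC)CC)[C@H]2C(=C)C(=O)O[C@@H]2/C=C(/C)C2=CC(=O)[C@@]1(C)O2 | intermediate
23 | target CNP0562373.1 | C=C(C)C(=O)O[C@H]1[C@@H](O)[C@H]2C(=C)C(=O)O[C@@H]2/C=C(/C)C2=CC(=O)[C@@]1(C)O2 | target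

**Totals.** Total step count: 18. Longest linear sequence: 15 steps (steps 4 to 18, from aldehyde 5); the ketone branch (steps 1 to 3) joins at step 8.

**Steps most likely to fail and fallbacks**

Step 8 (key step, proposed new method). The diketonate may not open the tertiary epoxide carbon, may open the epoxide at C9 in the 6-endo mode to a pyranone, or the C9 alkoxide may undergo retro-aldol cleavage of C9–C10. The fallback uses known chemistry and builds the furanone before the C9–C10 bond; it sets out from ketone 4 and aldehyde 5 and comes back at 12. The lithium enolate of 4 (LiN(SiMe3)2, THF, −78 °C) is condensed with racemic ethyl 2-(tert-butyldimethylsilyloxy)propanoate (Claisen condensation) to the silyloxy diketone F1. Aqueous HCl in THF removes the silyl group and cyclodehydrates the α'-hydroxy-1,3-diketone (the classical acid-mediated 3(2H)-furanone synthesis) to the 2-methylfuranone F2. Deprotonation of F2 at C10 with LiN(i-Pr)2 at −78 °C and aldol addition to 5 (Felkin–Anh control at C9) should give 12 together with its C10 epimer, to be separated by chromatography.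

Step 17. Oligomerisation may win over closure of the strained ten-membered ring, or the cyclic chromium transition state may give syn instead of anti addition, leading to the wrong C6/C7 diastereomer. The fallback changes the nucleophile and the transition-state type; it sets out from 20 and comes back at 22. Palladium-catalysed silylation of the allylic bromide with Me3SiSiMe3 (Pd2(dba)3 cat., THF) gives the allylsilane F3. BF3·OEt2 in CH2Cl2 at −78 °C then induces an intramolecular Hosomi–Sakurai allylation through an open transition state to the hydroxy ester 21, which camphorsulfonic acid lactonises to 22.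

Step 13. The α-silyloxy aldehyde with its β-methacryloyloxy group may lose methacrylate by β-elimination, or be reduced or pinacol-coupled by the low-valent chromium before the vinyl transfer occurs. The fallback replaces the organochromium addition by an aldol/elimination sequence; it sets out from 16 and comes back at 17. A Mukaiyama aldol addition of 1-methoxy-3-(phenylselanyl)-1-(trimethylsilyloxy)prop-1-ene (BF3·OEt2, CH2Cl2, −78 °C) gives the β-hydroxy selenide F4. Oxidation with H2O2/pyridine at 0 °C and syn-elimination of the selenoxide then unveil the 2-methylidene ester 17.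

**Further compounds**

F1 | step 8 | (5Z)-2-[(tert-butyldimethylsilyl)oxy]-7-[(4-methoxybenzyl)oxy]-5-methylhept-5-ene-3,5-dione-type silyloxy diketone (racemic at the silyloxy carbon; 1,3-diketone at C1/C3) | CC(O[Si](C)(C)C(C)(C)C)C(=O)CC(=O)/C(C)=C\COCc1ccc(OC)cc1
F2 | step 8 | 5-[(2Z)-4-(4-methoxybenzyloxy)but-2-en-2-yl]-2-methylfuran-3(2H)-one (racemic) | CC1OC(/C(C)=C\COCc2ccc(OC)cc2)=CC1=O
F3 | step 17 | methyl (Z)-2-[(trimethylsilyl)methyl]enoate analogue of 20 (allylsilane Z-enal) | C=C(C)C(=O)O[C@@H]([C@@H](O[Si](CC)(CC)CC)/C=C(\C[Si](C)(C)C)C(=O)OC)[C@]1(C)OC(/C(C)=C\C=O)=CC1=O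
F4 | step 13 | methyl 3-hydroxy-2-[(phenylselanyl)methyl] ester aldol adduct of 16 (mixture at C7 and C11) | C=C(C)C(=O)O[C@@H]([C@@H](O[Si](CC)(CC)CC)C(O)C(C[Se]c1ccccc1)C(=O)OC)[C@]1(C)OC(/C(C)=C\COCc2ccc(OC)cc2)=CC1=O
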